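**Plan**
The target is a 6-aryl apigenin in which O1 (on C8a) and the C4 carbonyl carbon (on C4a) sit on neighbouring carbons of ring A, with the C5 oxygen next to C4a.
Retrosynthesis: three benzyl ethers are removed, then C8a–O1, C4a–C4 and O1–C2 are cut together, giving a C4a≡C8a aryne of ring A and 3-[4-(benzyloxy)phenyl]propiolic acid (ring B plus C2–C3–C4).
The aryne precursor, an ortho-silylaryl triflate, goes back through a bromophenol to a symmetric 4-aryl-3,5-bis(benzyloxy)phenol; its ring A–ring D bond is cut to a ring D arylmagnesium reagent and 2,6-bis(benzyloxy)-1,4-benzoquinone.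
Forward: ring D is joined to the ring A quinone, ring A is rearomatised and armed with bromine, then silicon and triflate, and ring C is closed in the aryne step with the acid that carries ring B.
The benzyl groups, chosen because hydrogenolysis spares the ring D methyl ether and methyl ester, come off last.
Stereochemistry: the target has no stereocentre and no stereogenic double bond, so nothing has to be controlled.

Key step: step 8

Remark: 3,5-bis(benzyloxy)phenol and 1-(benzyloxy)-4-ethynylbenzene are taken as purchasable, and the ring A–ring D axis (flanked by two hydroxyl groups and one methoxy group) is taken as freely rotating.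

**Route**

Step 1
Reactants: 1 3,5-bis(benzyloxy)phenol
Product: 2 2,6-bis(benzyloxy)-1,4-benzoquinone
Conditions: (KSO3)2NO (2.2 equiv), KH2PO4, H2O/acetone, 0 °C to rt
Reagents that add atoms: potassium nitrosodisulfonate (KSO3)2NO, [K+].[K+].[O]N(S(=O)(=O)[O-])S(=O)(=O)[O-]
Why: Teuber oxidation, in which two equivalents of the nitroxyl radical convert a phenol with a free para position into the para-quinone by hydrogen abstraction and oxygen transfer to the para carbon, while the benzyl ethers are inert to the reagent.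

Step 2
Reactants: 3 methyl 3-iodo-4-methoxybenzoate; 2 2,6-bis(benzyloxy)-1,4-benzoquinone
Product: 5 methyl 3-[2,6-bis(benzyloxy)-1-hydroxy-4-oxocyclohexa-2,5-dien-1-yl]-4-methoxybenzoate, via arylmagnesium chloride 4 (not isolated)
Conditions: 3, i-PrMgCl·LiCl (1.1 equiv), THF, −40 °C; cannulate into 2, THF, −78 °C; sat. aq. NH4Cl
Reagents that add atoms: none
Why: Iodine–magnesium exchange with i-PrMgCl·LiCl at low temperature leaves the methyl ester intact, and the arylmagnesium then adds 1,2 to the C1 carbonyl group of 2 (Grignard addition to a quinone giving a para-quinol), which is the more electrophilic carbonyl because the C4 carbonyl group is deactivated as a doubly vinylogous ester and because magnesium can chelate between the C1 oxygen and a neighbouring benzyloxy oxygen.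

Step 3
Reactants: 5 methyl 3-[2,6-bis(benzyloxy)-1-hydroxy-4-oxocyclohexa-2,5-dien-1-yl]-4-methoxybenzoate
Product: 6 methyl 3-[2,6-bis(benzyloxy)-4-hydroxyphenyl]-4-methoxybenzoate
Conditions: Zn dust, AcOH/THF, rt
Reagents that add atoms: none
Why: Reductive aromatisation of a para-quinol with zinc in acetic acid, in which two-electron reduction of the cross-conjugated dienone expels the tertiary hydroxyl group as water and leaves a phenol whose oxygen is para to the new biaryl bond.

Step 4
Reactants: 6 methyl 3-[2,6-bis(benzyloxy)-4-hydroxyphenyl]-4-methoxybenzoate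
Product: 7 methyl 3-[2,6-bis(benzyloxy)-3-bromo-4-hydroxyphenyl]-4-methoxybenzoate
Conditions: NBS (1.0 equiv), CH2Cl2, −78 to 0 °C
Reagents that add atoms: N-bromosuccinimide, O=C1CCC(=O)N1Br
Why: Electrophilic aromatic bromination, for which the two positions ortho to the hydroxyl group are equivalent and are the only free sites of the phloroglucinol-type ring, ring D is deactivated by its ester, and one equivalent of NBS at low temperature should stop at the monobromide.

Step 5
Reactants: 7 methyl 3-[2,6-bis(benzyloxy)-3-bromo-4-hydroxyphenyl]-4-methoxybenzoate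
Product: 8 methyl 3-[2,6-bis(benzyloxy)-3-bromo-4-[(trimethylsilyl)oxy]phenyl]-4-methoxybenzoate
Conditions: HMDS, THF, 70 °C; evaporate, use crude
Reagents that add atoms: hexamethyldisilazane, C[Si](C)(C)N[Si](C)(C)C
Why: O-Silylation of the phenol with HMDS gives the trimethylsilyl ether with ammonia as the only co-product and places silicon on the oxygen next to the bromide for the shift in step 6.

Step 6
Reactants: 8 methyl 3-[2,6-bis(benzyloxy)-3-bromo-4-[(trimethylsilyl)oxy]phenyl]-4-methoxybenzoate
Product: 10 methyl 3-[2,6-bis(benzyloxy)-4-(trifluoromethanesulfonyloxy)-3-(trimethylsilyl)phenyl]-4-methoxybenzoate, via lithium silylphenoxide 9 (not isolated)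
Conditions: n-BuLi (1.05 equiv), THF, −100 °C; then Tf2O, −100 to −78 °C
Reagents that add atoms: trifluoromethanesulfonic anhydride, O=S(=O)(OS(=O)(=O)C(F)(F)F)C(F)(F)F
Why: Bromine–lithium exchange at −100 °C on a bromide flanked by two oxygen substituents should outrun attack of n-BuLi on the distant methyl ester, the aryllithium is consumed at once by the intramolecular 1,3 O-to-C silyl shift (retro-Brook rearrangement), and the resulting phenoxide is trapped by O-triflation.

Step 7
Reactants: 11 1-(benzyloxy)-4-ethynylbenzene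
Product: 13 3-[4-(benzyloxy)phenyl]prop-2-ynoic acid, via lithium acetylide 12 (not isolated)
Conditions: n-BuLi, THF, −78 °C; CO2; aq. HCl
Reagents that add atoms: carbon dioxide, O=C=O
Why: Deprotonation of the terminal alkyne with n-BuLi and carboxylation of the lithium acetylide with CO2 is the standard entry to arylpropiolic acids, and the aryl benzyl ether is inert at −78 °C.

Step 8
Reactants: 10 methyl 3-[2,6-bis(benzyloxy)-4-(trifluoromethanesulfonyloxy)-3-(trimethylsilyl)phenyl]-4-methoxybenzoate; 13 3-[4-(benzyloxy)phenyl]prop-2-ynoic acid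
Product: 16 methyl 3-[5,7-bis(benzyloxy)-2-[4-(benzyloxy)phenyl]-4-oxo-4H-chromen-6-yl]-4-methoxybenzoate, via ring A aryne 14 (not isolated), via ortho-acyl phenoxide 15 (not isolated)
Conditions: 13 (1.5 equiv), CsF (4 equiv), THF, 125 °C, sealed tube
Reagents that add atoms: none
Why: Fluoride attacks silicon of 10 and loss of triflate gives aryne 14 (C4a≡C8a); the cesium carboxylate of 13 adds through oxygen to C8a, the aryl anion formed at C4a attacks its own ester carbonyl group (4-exo-trig), and the strained four-membered alkoxide opens to the ortho-acyl phenoxide 15, so the net result is insertion of the aryne into the C–O bond of the acid, a known reaction type of carboxylic acids with ortho-silylaryl triflates that runs on to flavones with arylpropiolic acids. Ring C then closes by 6-endo-dig oxa-Michael addition of the C8a phenoxide to the ynone (O1–C2), and protonation of the vinyl anion gives the 4-pyranone. No stereocentre is formed. The step needs regioselective addition to the unsymmetrical aryne: the C5 benzyloxy group next to C4a distorts and polarises the triple bond, shields C4a and stabilises negative charge there inductively, so oxygen should enter at the distal C8a and the acyl carbon at C4a. It also needs acyl transfer to win over protonation of the aryl anion, which the aprotic medium and high temperature favour, and 6-endo closure to win over 5-exo closure to an aurone, which aprotic basic conditions with reversible addition should favour.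

Step 9
Reactants: 16 methyl 3-[5,7-bis(benzyloxy)-2-[4-(benzyloxy)phenyl]-4-oxo-4H-chromen-6-yl]-4-methoxybenzoate
Product: 17 methyl 3-[5,7-dihydroxy-2-(4-hydroxyphenyl)-4-oxo-4H-chromen-6-yl]-4-methoxybenzoate (CNP0261185.0)
Conditions: H2 (1 atm), 10% Pd/C, EtOAc/MeOH, rt
Reagents that add atoms: none
Why: Catalytic hydrogenolysis of aryl benzyl ethers, under which the pyranone double bond of a flavone, the aryl methyl ether and the methyl ester are normally inert at one atmosphere of hydrogen and room temperature.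

**Compound list**

1 | 3,5-bis(benzyloxy)phenol | Oc1cc(OCc2ccccc2)cc(OCc3ccccc3)c1 | starting material
2 | 2,6-bis(benzyloxy)-1,4-benzoquinone | O=C1C=C(OCc2ccccc2)C(=O)C(OCc3ccccc3)=C1 | intermediate
3 | methyl 3-iodo-4-methoxybenzoate | COC(=O)c1ccc(OC)c(I)c1 | starting material
4 | [2-methoxy-5-(methoxycarbonyl)phenyl]magnesium chloride (LiCl complex) | COC(=O)c1ccc(OC)c([Mg]Cl)c1 | intermediate
5 | methyl 3-[2,6-bis(benzyloxy)-1-hydroxy-4-oxocyclohexa-2,5-dien-1-yl]-4-methoxybenzoate | COC(=O)c1ccc(OC)c(C2(O)C(OCc3ccccc3)=CC(=O)C=C2OCc4ccccc4)c1 | intermediate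
6 | methyl 3-[2,6-bis(benzyloxy)-4-hydroxyphenyl]-4-methoxybenzoate | COC(=O)c1ccc(OC)c(-c2c(OCc3ccccc3)cc(O)cc2OCc4ccccc4)c1 | intermediate
7 | methyl 3-[2,6-bis(benzyloxy)-3-bromo-4-hydroxyphenyl]-4-methoxybenzoate | COC(=O)c1ccc(OC)c(-c2c(OCc3ccccc3)cc(O)c(Br)c2OCc4ccccc4)c1 | intermediate
8 | methyl 3-[2,6-bis(benzyloxy)-3-bromo-4-[(trimethylsilyl)oxy]phenyl]-4-methoxybenzoate | COC(=O)c1ccc(OC)c(-c2c(OCc3ccccc3)cc(O[Si](C)(C)C)c(Br)c2OCc4ccccc4)c1 | intermediate
9 | lithium 3,5-bis(benzyloxy)-4-[2-methoxy-5-(methoxycarbonyl)phenyl]-2-(trimethylsilyl)phenoxide | COC(=O)c1ccc(OC)c(-c2c(OCc3ccccc3)cc(O[Li])c([Si](C)(C)C)c2OCc4ccccc4)c1 | intermediate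
10 | methyl 3-[2,6-bis(benzyloxy)-4-(trifluoromethanesulfonyloxy)-3-(trimethylsilyl)phenyl]-4-methoxybenzoate | COC(=O)c1ccc(OC)c(-c2c(OCc3ccccc3)cc(OS(=O)(=O)C(F)(F)F)c([Si](C)(C)C)c2OCc4ccccc4)c1 | intermediate
11 | 1-(benzyloxy)-4-ethynylbenzene | C#Cc1ccc(OCc2ccccc2)cc1 | starting material
12 | lithium [4-(benzyloxy)phenyl]acetylide | [Li]C#Cc1ccc(OCc2ccccc2)cc1 | intermediate
13 | 3-[4-(benzyloxy)phenyl]prop-2-ynoic acid | OC(=O)C#Cc1ccc(OCc2ccccc2)cc1 | intermediate
14 | methyl 3-[2,6-bis(benzyloxy)-3,4-didehydrophenyl]-4-methoxybenzoate (ring A aryne, C4a≡C8a) | COC(=O)c1ccc(OC)c(C2=C(OCc3ccccc3)C#CC=C2OCc4ccccc4)c1 | intermediate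
15 | cesium 3,5-bis(benzyloxy)-2-{3-[4-(benzyloxy)phenyl]prop-2-ynoyl}-4-[2-methoxy-5-(methoxycarbonyl)phenyl]phenoxide | COC(=O)c1ccc(OC)c(-c2c(OCc3ccccc3)cc([O-])c(C(=O)C#Cc4ccc(OCc5ccccc5)cc4)c2OCc6ccccc6)c1.[Cs+] | intermediate
16 | methyl 3-[5,7-bis(benzyloxy)-2-[4-(benzyloxy)phenyl]-4-oxo-4H-chromen-6-yl]-4-methoxybenzoate | COC(=O)c1ccc(OC)c(-c2c(OCc3ccccc3)cc4oc(-c5ccc(OCc6ccccc6)cc5)cc(=O)c4c2OCc7ccccc7)c1 | intermediate
17 | methyl 3-[5,7-dihydroxy-2-(4-hydroxyphenyl)-4-oxo-4H-chromen-6-yl]-4-methoxybenzoate | COC(=O)c1ccc(OC)c(-c2c(O)cc3oc(-c4ccc(O)cc4)cc(=O)c3c2O)c1 | target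

**Step count**
Total: 9 steps. Longest linear sequence: 8 steps (steps 1 to 6, then 8 and 9, from compound 1). Step 7 is a one-step side branch.

**Steps most likely to fail**

Step 8. The aryl anion at C4a may be protonated before it reaches the ester carbonyl group, giving O-arylation without acyl transfer. The propiolate may also lose CO2 at 125 °C, the carboxylate may add to the aryne in the wrong orientation, or ring closure may run 5-exo. The fallback sets out from 6 and 11 and returns at 16. Iodination of 6 with NIS in CH2Cl2 at low temperature should give methyl 3-[2,6-bis(benzyloxy)-4-hydroxy-3-iodophenyl]-4-methoxybenzoate F1. A carbonylative Sonogashira annulation of F1 with alkyne 11 (CO at 1 atm, Pd(PPh3)2Cl2, Et2NH, DMF, 60 to 100 °C) would place CO between C4a and the alkyne. The diethylamine adduct of the resulting ynone closes ring C to the flavone 16. Oxygen stays on C8a throughout, so no regiochemical question arises.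

Step 6. n-BuLi or the aryllithium may add to the methyl ester of ring D in competition with exchange and silyl migration, or the aryllithium may be protonated with loss of the bromine. The fallback sets out from 7 and returns at 10, and removes the electrophilic ester for the organolithium stage. Saponification of 7 (LiOH, THF/H2O) gives 3-[2,6-bis(benzyloxy)-3-bromo-4-hydroxyphenyl]-4-methoxybenzoic acid F2. Double deprotonation with n-BuLi (2 equiv), bromine–lithium exchange with t-BuLi (2 equiv) at −78 °C, quench with excess TMSCl and a buffered (pH 7) hydrolytic work-up that cleaves the O-silyl groups should give 3-[2,6-bis(benzyloxy)-4-hydroxy-3-(trimethylsilyl)phenyl]-4-methoxybenzoic acid F3. Selective esterification of the carboxylate (MeI, KHCO3, DMF) gives methyl 3-[2,6-bis(benzyloxy)-4-hydroxy-3-(trimethylsilyl)phenyl]-4-methoxybenzoate F4. Triflation (Tf2O, pyridine, CH2Cl2, 0 °C) then gives 10.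

Step 2. Single-electron transfer from the arylmagnesium reagent to the quinone may give reduction and homocoupling, or addition may occur at the C4 carbonyl group or in conjugate fashion. The fallback sets out from 2 and 3 and returns at 6, forming the biaryl bond by cross-coupling instead.
- Reduction of 2 with Na2S2O4 (EtOAc/H2O) gives 2,6-bis(benzyloxy)benzene-1,4-diol F5.
- The unhindered hydroxyl group is silylated (TBSCl, imidazole, DMF, 0 °C) to 2,6-bis(benzyloxy)-4-[(tert-butyldimethylsilyl)oxy]phenol F6.
- The hindered hydroxyl group is triflated (Tf2O, pyridine) to 2,6-bis(benzyloxy)-4-[(tert-butyldimethylsilyl)oxy]phenyl trifluoromethanesulfonate F7.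
- Miyaura borylation of 3 (B2pin2, Pd(dppf)Cl2, KOAc, dioxane, 80 °C) gives methyl 4-methoxy-3-(4,4,5,5-tetramethyl-1,3,2-dioxaborolan-2-yl)benzoate F8.
- Suzuki–Miyaura coupling of F7 with F8 (Pd(OAc)2, SPhos, K3PO4, toluene/H2O, 90 °C) gives methyl 3-[2,6-bis(benzyloxy)-4-[(tert-butyldimethylsilyl)oxy]phenyl]-4-methoxybenzoate F9.
- TBAF in THF then gives 6.

**Further compounds**

F1 | step 8 | methyl 3-[2,6-bis(benzyloxy)-4-hydroxy-3-iodophenyl]-4-methoxybenzoate | COC(=O)c1ccc(OC)c(-c2c(OCc3ccccc3)cc(O)c(I)c2OCc4ccccc4)c1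
F2 | step 6 | 3-[2,6-bis(benzyloxy)-3-bromo-4-hydroxyphenyl]-4-methoxybenzoic acid | OC(=O)c1ccc(OC)c(-c2c(OCc3ccccc3)cc(O)c(Br)c2OCc4ccccc4)c1
F3 | step 6 | 3-[2,6-bis(benzyloxy)-4-hydroxy-3-(trimethylsilyl)phenyl]-4-methoxybenzoic acid | OC(=O)c1ccc(OC)c(-c2c(OCc3ccccc3)cc(O)c([Si](C)(C)C)c2OCc4ccccc4)c1
F4 | step 6 | methyl 3-[2,6-bis(benzyloxy)-4-hydroxy-3-(trimethylsilyl)phenyl]-4-methoxybenzoate | COC(=O)c1ccc(OC)c(-c2c(OCc3ccccc3)cc(O)c([Si](C)(C)C)c2OCc4ccccc4)c1
F5 | step 2 | 2,6-bis(benzyloxy)benzene-1,4-diol | Oc1cc(OCc2ccccc2)c(O)c(OCc3ccccc3)c1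
F6 | step 2 | 2,6-bis(benzyloxy)-4-[(tert-butyldimethylsilyl)oxy]phenol | CC(C)(C)[Si](C)(C)Oc1cc(OCc2ccccc2)c(O)c(OCc3ccccc3)c1
F7 | step 2 | 2,6-bis(benzyloxy)-4-[(tert-butyldimethylsilyl)oxy]phenyl trifluoromethanesulfonate | CC(C)(C)[Si](C)(C)Oc1cc(OCc2ccccc2)c(OS(=O)(=O)C(F)(F)F)c(OCc3ccccc3)c1
F8 | step 2 | methyl 4-methoxy-3-(4,4,5,5-tetramethyl-1,3,2-dioxaborolan-2-yl)benzoate | COC(=O)c1ccc(OC)c(B2OC(C)(C)C(C)(C)O2)c1
F9 | step 2 | methyl 3-[2,6-bis(benzyloxy)-4-[(tert-butyldimethylsilyl)oxy]phenyl]-4-methoxybenzoate | COC(=O)c1ccc(OC)c(-c2c(OCc3ccccc3)cc(O[Si](C)(C)C(C)(C)C)cc2OCc4ccccc4)c1
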